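Readings and results were generated by integration with made-up constants; scatter was added.

- Start from the gap between Q lost and D found, the share of the charge in an unseen stage. In alder at 8.00 min, Q stood at 41% and D at 40%, so the gap was 19.0%.
- I took two first-order steps, with X held (pseudo-first-order). The alder reading of Q gave a first clock of 0.111 min⁻¹.
- Integrating both steps removes time. With a fraction x of Q left, the gap is (x − x^c)/(c − 1).
- Here c is the clock ratio, the second clock over the first. The alder reading, iterated, gave 2.74.
- I drew the alder curve from that. Q started down at 1.11 mM min⁻¹ while D started flat.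
- On my curve the gap peaked near 20.4% after 5.22 min. In the alder readings D met Q near 8.00 min, and D levelled at the charge, reading 101% at 120 min.
- In maple, with L at 30 µM, the first clock read 0.0938 min⁻¹ and the clock ratio 1.53, lower than in alder. So I tied the second clock to L.

common to all: Q 10 mM; X 0.42 mM (held); G 16 µM
- alder: L 61 µM; the very flask that is asked about, followed so far
- maple: L 30 µM; run made earlier
- flask: L 61 µM

alder run (percent of the Q charged)

| time / min | D / % | Q / % |
|---|---|---|
| 8.00 | 40 | 41 |
| 25.0 | 90 | 7 |
| 40.0 | 98 | 0 |
| 60.0 | 97 | 0 |
| 90.0 | 99 | 0 |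
| 120 | 101 | 0 |

maple run (percent of the Q charged)

| time / h | D / % | Q / % |
|---|---|---|
| 0.500 | 85 | 6 |
| 1.00 | 99 | 2 |
| 1.50 | 98 | 1 |
| 2.50 | 99 | 1 |
| 4.00 | 99 | 0 |
| 8.00 | 102 | 0 |

(standard deviation of a reading: 2 percentage points)

- the numbers in the tables scatter by 2 percentage points (one standard deviation)
- at the start none of X is in solution
- "the catalyst" is G with its forms; L is a second catalyst
- no earlier run changes the charge of G; that part of a forecast is a guess

- factor on the rate of making D when 20% of the Q are converted if G is charged twice over
- factor on the rate when 20% of the Q are converted if G is charged at 3.0 µM instead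

- In my reckoning the rate of making D is the second clock times the gap, and at 20% conversion the alder gap comes to 14.8%.
- I guessed that the first clock follows G, with L and so the second clock held as in alder. Doubled G gives a clock ratio of 1.37 and a factor of 1.16. With 3.0 µM G, the ratio is 14.6 and the factor 0.378.
- The forecast gave 1.15 (1.03 to 1.35) and 0.38 (0.2 to 0.55). Of Q's fall it said “so halving L barely changes it”. My first factor stood slightly above its value.

- The flask gave 1.16 for doubled G and 0.387 for 3.0 µM G.

    Q + G ⇌ G + J (K = 1.80, k = 140 M⁻¹ s⁻¹)
    E + L + J → L + D (k = 3.00 × 10⁵ M⁻² s⁻¹)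
    X ⇌ E, rate k3*(csat - [E]) (kL = 0.0920 s⁻¹)
    G → Z (k = 1.60 × 10⁻⁷ s⁻¹)

- The flask reached 20% conversion at 1.76 min, with D being made at 31.2 mM h⁻¹. The clock ratio, times the first clock, the gap and the charge of Q, gave 27.1 mM h⁻¹ for that moment, less than the flask's rate, at 0.869 of it.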